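**Retrosynthetic overview**
- Huazhongilexin ⇐ O-debenzylation and ester reduction of the all-trans dimethyl 2,5-diaryloxolane-3,4-dicarboxylate.
- Oxolane diester ⇐ acid methanolysis/rearrangement of a C2-symmetric 3,6-diaryl-furo[3,4-c]furan-1,4-dione (bis-lactone).
- Bis-lactone ⇐ one-flask twofold Evans syn aldol plus twofold auxiliary-expelling lactonisation of succinyl bis(oxazolidinone) with two ArCHO: two C–C bonds, four stereocentres and both lactone rings in one operation.
- Bis-imide ⇐ succinyl chloride + (S)-4-benzyl-2-oxazolidinone; ArCHO ⇐ syringaldehyde + benzyl bromide.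
- Ring order: the two γ-lactone rings together (key step), then the oxolane ring, formed as both lactones open.

Assumption: the target is the all-trans (2S,3R,4R,5S) isomer as given in the SMILES; Ar = 4-(benzyloxy)-3,5-dimethoxyphenyl. The route is a paper design; nothing here has been run.

**Step 1**
Reactants: 1 syringaldehyde (4-hydroxy-3,5-dimethoxybenzaldehyde)
Product: 2 4-(benzyloxy)-3,5-dimethoxybenzaldehyde
Conditions: BnBr (1.1 equiv), K2CO3 (1.5 equiv), DMF, 60 °C
Reagents that add atoms: benzyl bromide, BrCc1ccccc1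
Why: Williamson etherification (SN2) of the phenoxide gives an ether that survives boron enolates, HCl/MeOH and LiAlH4 and keeps the ring electron-rich for the later benzylic ionisation; no stereocentre is formed.

**Step 2**
Reactants: 3 succinyl chloride (1.0 equiv); 4 (S)-4-benzyl-1,3-oxazolidin-2-one (2.1 equiv)
Product: 5 1,4-bis[(4S)-4-benzyl-2-oxo-1,3-oxazolidin-3-yl]butane-1,4-dione
Conditions: 4, n-BuLi (2.1 equiv), THF, −78 °C; then 3, −78 to 0 °C
Reagents that add atoms: none
Why: Twofold N-acylation of the lithium oxazolidinide by the diacid chloride gives the C2-symmetric bis-imide; both stereocentres come unchanged from 4.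

**Step 3 (key step)**
Reactants: 5 1,4-bis[(4S)-4-benzyl-2-oxo-1,3-oxazolidin-3-yl]butane-1,4-dione; 2 4-(benzyloxy)-3,5-dimethoxybenzaldehyde (2.3 equiv)
Product: 8 (3S,3aS,6S,6aS)-3,6-bis[4-(benzyloxy)-3,5-dimethoxyphenyl]tetrahydrofuro[3,4-c]furan-1,4-dione, via bis(dibutylboryl) dienolate 6 (not isolated), via bis-syn-aldol diol 7 (not isolated)
Conditions: Bu2BOTf (2.6 equiv), iPr2NEt (3.0 equiv), CH2Cl2, −78 to 0 °C; then 2, −78 to 0 °C; pH 7 buffer, MeOH, 30% H2O2, 0 °C; crude, DMAP (0.2 equiv), CH2Cl2, 23 °C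
Reagents that add atoms: none
Why: Proposed new method: twofold soft enolisation gives the Z,Z bis(boron enolate) 6, and each terminus adds to 2 through a closed Zimmerman–Traxler chair in which the auxiliary carbonyl lies anti to the enolate oxygen and the 4-benzyl group blocks one face, so both α-carbons and both carbinol carbons become S (Evans syn, C2-symmetric 7); after B–O cleavage each benzylic hydroxyl sits 1,4 to the distal imide carbonyl and, under DMAP catalysis, acylates itself 5-exo, expelling 4 and closing both lactones of the cis-fused bicycle with both aryl groups exo; the closest known chemistry is the Evans syn aldol of succinate half-ester imides with in-situ γ-lactonisation and the twofold aldol of succinamide dianions.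

**Step 4**
Reactants: 8 (3S,3aS,6S,6aS)-3,6-bis[4-(benzyloxy)-3,5-dimethoxyphenyl]tetrahydrofuro[3,4-c]furan-1,4-dione
Product: 9 dimethyl (2S,3S,4S,5S)-2,5-bis[4-(benzyloxy)-3,5-dimethoxyphenyl]oxolane-3,4-dicarboxylate
Conditions: HCl (1.25 M in MeOH), 1,4-dioxane, 60 °C
Reagents that add atoms: methanol, CO
Why: Acid-catalysed bis-lactone-to-tetrahydrofuran rearrangement (lactone methanolysis and alkyl–oxygen ionisation at the electron-rich benzylic carbons, Fischer esterification, 5-exo capture of the benzylic cation by the other benzylic oxygen); ring C3 and C4 keep the configuration set in step 3 and are trans, while C2 and C5 equilibrate through the cation to the all-trans isomer, the thermodynamic minimum.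

**Step 5**
Reactants: 9 dimethyl (2S,3S,4S,5S)-2,5-bis[4-(benzyloxy)-3,5-dimethoxyphenyl]oxolane-3,4-dicarboxylate
Product: 10 [(2S,3R,4R,5S)-2,5-bis[4-(benzyloxy)-3,5-dimethoxyphenyl]oxolane-3,4-diyl]dimethanol
Conditions: LiAlH4 (2.5 equiv), THF, 0 to 23 °C; Rochelle salt work-up
Reagents that add atoms: none
Why: Hydride reduction of both esters to primary alcohols leaves the aryl benzyl ethers and the cyclic ether untouched; the four stereocentres are unchanged (the 3,4 descriptors switch from S to R only because CH2OH ranks below the ring carbon).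

**Step 6**
Reactants: 10 [(2S,3R,4R,5S)-2,5-bis[4-(benzyloxy)-3,5-dimethoxyphenyl]oxolane-3,4-diyl]dimethanol
Product: 11 Huazhongilexin, [(2S,3R,4R,5S)-2,5-bis(4-hydroxy-3,5-dimethoxyphenyl)oxolane-3,4-diyl]dimethanol
Conditions: H2 (1 atm), Pd/C (10 wt %), EtOAc–MeOH 4:1, 23 °C, stopped at full conversion
Reagents that add atoms: none
Why: Catalytic hydrogenolysis cleaves the two aryl benzyl ethers faster than the hindered ring C–O bonds when run at 1 atm in EtOAc and stopped promptly; no stereocentre is touched.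

**Compound list**
1 | syringaldehyde (4-hydroxy-3,5-dimethoxybenzaldehyde) | COc1cc(C=O)cc(OC)c1O | starting material
2 | 4-(benzyloxy)-3,5-dimethoxybenzaldehyde | COc1cc(C=O)cc(OC)c1OCc1ccccc1 | intermediate
3 | succinyl chloride | O=C(Cl)CCC(Cl)=O | starting material
4 | (S)-4-benzyl-1,3-oxazolidin-2-one | O=C1N[C@@H](Cc2ccccc2)CO1 | starting material
5 | 1,4-bis[(4S)-4-benzyl-2-oxo-1,3-oxazolidin-3-yl]butane-1,4-dione | O=C(CCC(=O)N1[C@@H](Cc2ccccc2)COC1=O)N1[C@@H](Cc2ccccc2)COC1=O | intermediate
6 | (4S,4'S)-3,3'-[(1Z,3Z)-1,4-bis(dibutylboranyloxy)buta-1,3-diene-1,4-diyl]bis(4-benzyl-1,3-oxazolidin-2-one) | CCCCB(CCCC)O/C(=C\C=C(/OB(CCCC)CCCC)N1[C@@H](Cc2ccccc2)COC1=O)N1[C@@H](Cc2ccccc2)COC1=O | intermediate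
7 | (2S,3S)-1,4-bis[(4S)-4-benzyl-2-oxo-1,3-oxazolidin-3-yl]-2,3-bis{(S)-[4-(benzyloxy)-3,5-dimethoxyphenyl](hydroxy)methyl}butane-1,4-dione | O=C([C@H]([C@H](O)c3cc(OC)c(OCc4ccccc4)c(OC)c3)[C@@H]([C@H](O)c3cc(OC)c(OCc4ccccc4)c(OC)c3)C(=O)N1[C@@H](Cc2ccccc2)COC1=O)N1[C@@H](Cc2ccccc2)COC1=O | intermediate
8 | (3S,3aS,6S,6aS)-3,6-bis[4-(benzyloxy)-3,5-dimethoxyphenyl]tetrahydrofuro[3,4-c]furan-1,4-dione | O=C1O[C@H](c3cc(OC)c(OCc4ccccc4)c(OC)c3)[C@@H]2[C@H]1[C@@H](c5cc(OC)c(OCc6ccccc6)c(OC)c5)OC2=O | intermediate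
9 | dimethyl (2S,3S,4S,5S)-2,5-bis[4-(benzyloxy)-3,5-dimethoxyphenyl]oxolane-3,4-dicarboxylate | COc1cc([C@H]2O[C@H](c3cc(OC)c(OCc4ccccc4)c(OC)c3)[C@@H](C(=O)OC)[C@@H]2C(=O)OC)cc(OC)c1OCc1ccccc1 | intermediate
10 | [(2S,3R,4R,5S)-2,5-bis[4-(benzyloxy)-3,5-dimethoxyphenyl]oxolane-3,4-diyl]dimethanol | COc1cc([C@H]2O[C@H](c3cc(OC)c(OCc4ccccc4)c(OC)c3)[C@@H](CO)[C@@H]2CO)cc(OC)c1OCc1ccccc1 | intermediate
11 | Huazhongilexin, [(2S,3R,4R,5S)-2,5-bis(4-hydroxy-3,5-dimethoxyphenyl)oxolane-3,4-diyl]dimethanol | COc1cc([C@H]2O[C@H](c3cc(OC)c(O)c(OC)c3)[C@@H](CO)[C@@H]2CO)cc(OC)c1O | target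

**Totals**
Total steps: 6. Longest linear sequence: 5 steps (1 → 2 → 8 → 9 → 10 → 11; the branch 3 + 4 → 5 joins at step 3).

**Three steps most likely to fail**

Step 3. The second enolisation and the second, more hindered aldol may stall at the mono-adduct, or retro-aldol may compete during lactonisation. The fallback sets out from 2 and comes back at 8; it makes the bond between the two α-carbons first and the benzylic C–O bonds last. Twofold Stobbe condensation of 2 with diethyl succinate (KOtBu, tBuOH, reflux; then KOH, aqueous EtOH) gives (2E,3E)-2,3-bis{[4-(benzyloxy)-3,5-dimethoxyphenyl]methylidene}butanedioic acid F1. Homogeneous asymmetric hydrogenation (H2 5 atm, [Rh(cod)((S,S)-Et-DuPhos)]OTf, MeOH, Et3N) gives (2R,3R)-2,3-bis{[4-(benzyloxy)-3,5-dimethoxyphenyl]methyl}butanedioic acid F2; the ligand sense is assigned by analogy with arylidenesuccinate half-esters and is not certain, so the antipodal ligand is used if the S,S acid forms. Twofold benzylic hydride abstraction with DDQ (2.2 equiv, 1,4-dioxane, 80 °C) and capture of each cation by the distal carboxyl closes both lactones to give 8; any benzylic epimer of 8 is funnelled to 9 in step 4.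

Step 4. The benzylic cation can close irreversibly onto the other electron-rich ring (aryltetralin), or stop at benzylic methyl ethers.

Step 6. Hydrogenolysis may also cleave the benzylic C–O bonds of the electron-rich oxolane. The fallback sets out from 10 and comes back at 11 with a non-reductive debenzylation: BCl3 (3 equiv) with pentamethylbenzene (6 equiv) as benzyl-cation scavenger, CH2Cl2, −78 °C, then MeOH quench. The ortho-methoxy-assisted cleavage of the aryl benzyl ethers is fast at this temperature, and any reversible ring ionisation returns to the all-trans isomer. No new compound is made on the way (F0).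

**Further compounds**
F1 | step 3 | (2E,3E)-2,3-bis{[4-(benzyloxy)-3,5-dimethoxyphenyl]methylidene}butanedioic acid | OC(=O)\C(=C\c1cc(OC)c(OCc2ccccc2)c(OC)c1)\C(=C/c1cc(OC)c(OCc2ccccc2)c(OC)c1)C(O)=O
F2 | step 3 | (2R,3R)-2,3-bis{[4-(benzyloxy)-3,5-dimethoxyphenyl]methyl}butanedioic acid | OC(=O)[C@H](Cc1cc(OC)c(OCc2ccccc2)c(OC)c1)[C@@H](Cc1cc(OC)c(OCc2ccccc2)c(OC)c1)C(O)=O
F0 | step 6 | none | none
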